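**Plan**

1. The target is read as C2-symmetric. Each half is a (2R)-oxane with a (Z) exocyclic alkene (CH2O cis to the linking chain) that carries at C-2 a (1S,2S,5R)-cyclopentan-1-ol (OH cis to isopropenyl, trans to the oxanyl group).
2. Cuts, in retrosynthetic order: (a) both cyclopentane C(OH)–C(isopropenyl) bonds (carbonyl-ene); (b) in each half the oxane O–C-2 bond together with the bond from the neighbouring cyclopentane CH to the carbinol carbon (alkoxypalladation–carbonylation); (c) both trisubstituted C=C bonds (twofold olefination of butanedial); (d) the C10 side chain at its alkyne.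
3. Enabling feature: each oxane oxygen sits on an allylic CH2 that holds C-2 in six-ring reach. C-2 and the cyclopentane carbon bonded to it are adjacent CH centres that are the two carbons of a (Z)-alkene in the open chain, and the carbinol carbon is a one-carbon unit that CO supplies.
4. Forward order: side-chain iodide, α-alkyl phosphonate, (Z,Z)-diester (chain joined in two directions), hexaene diol, both oxane rings (step 8), dialdehyde, both cyclopentanol rings (step 10).
5. Stereochemistry: (Z) alkenes from Lindlar reduction and the Ando olefination; absolute configuration of oxane C-2 and the adjacent carbon from the chiral ligand on palladium; the remaining four centres from these by 1,2-induction in the cyclic ene transition state.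

Key step: step 8

Assumption: one enantiomer of the ligand is taken to select the alkene face that gives the (2R) oxane; a single-arm model is to show which, and that is the one used.

**Route**

Step 1
Reactants: 1 but-3-yn-1-ol; 2 5-bromo-2-methylpent-2-ene
Product: 4 8-methylnon-7-en-3-yn-1-ol, via dilithium salt of but-3-yn-1-ol 3 (not isolated)
Conditions: n-BuLi (2.1 equiv), THF, −78 → 0 °C; then 2, DMPU, 0 °C → rt
Reagents that add atoms: none
Why: Acetylide alkylation: the carbanion of the dianion is far more nucleophilic than the alkoxide, so the primary bromide is displaced (SN2) at carbon only, and no stereocentre is formed.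

Step 2
Reactants: 4 8-methylnon-7-en-3-yn-1-ol
Product: 5 (3Z)-8-methylnona-3,7-dien-1-ol
Conditions: H2 (1 atm), Pd/CaCO3 poisoned with Pb(OAc)2, quinoline, hexane, rt
Reagents that add atoms: none
Why: Lindlar semihydrogenation adds H2 syn on the poisoned surface and stops at the (Z)-alkene, the trisubstituted alkene being too hindered to react; this (Z) geometry is what step 8 turns into the relative configuration of two stereocentres.

Step 3
Reactants: 5 (3Z)-8-methylnona-3,7-dien-1-ol
Product: 6 (3Z)-1-iodo-8-methylnona-3,7-diene
Conditions: I2, PPh3, imidazole, CH2Cl2, 0 °C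
Reagents that add atoms: iodine, II
Why: Appel-type iodination turns the primary alcohol into the iodide through the alkoxyphosphonium ion (SN2) and leaves both alkenes and the (Z) geometry untouched.

Step 4
Reactants: 7 ethyl 2-[bis(2-methylphenoxy)phosphoryl]acetate; 6 (3Z)-1-iodo-8-methylnona-3,7-diene
Product: 9 ethyl (5Z)-2-[bis(2-methylphenoxy)phosphoryl]-10-methylundeca-5,9-dienoate (racemic at C-2), via sodium enolate of the phosphonoacetate 8 (not isolated)
Conditions: NaH, THF–DMSO, 0 °C → rt; then 6, rt → 45 °C
Reagents that add atoms: none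
Why: SN2 alkylation of the stabilised phosphonoacetate anion by the primary iodide gives the α-alkyl Ando reagent; a slight excess of 7 holds back dialkylation, and the racemic centre formed is destroyed in step 6.

Step 5
Reactants: 10 2,5-dimethoxytetrahydrofuran (cis/trans mixture)
Product: 11 butanedial (succinaldehyde)
Conditions: H2O, 90 °C, MeOH distilled off; extraction into CH2Cl2, used at once
Reagents that add atoms: water, O
Why: Hydrolysis of the cyclic bis-acetal frees the dialdehyde, which is used fresh because it oligomerises on standing.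

Step 6
Reactants: 9 ethyl (5Z)-2-[bis(2-methylphenoxy)phosphoryl]-10-methylundeca-5,9-dienoate (2.3 equiv); 11 butanedial
Product: 13 diethyl (2Z,6Z)-2,7-bis[(3Z)-8-methylnona-3,7-dien-1-yl]octa-2,6-dienedioate, via sodium salt of the alkylated phosphonate 12 (not isolated)
Conditions: NaH, THF, 0 °C; then 11, −78 → 0 °C
Reagents that add atoms: none
Why: Ando modification of the Horner–Wadsworth–Emmons reaction: the electron-poor diaryl phosphonate makes collapse of the first-formed oxaphosphetane fast, so each aldehyde gives the (Z)-trisubstituted enoate with the ester cis to the new CH2 chain, as α-alkyl diaryl phosphonoacetates do with aliphatic aldehydes.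

Step 7
Reactants: 13 diethyl (2Z,6Z)-2,7-bis[(3Z)-8-methylnona-3,7-dien-1-yl]octa-2,6-dienedioate
Product: 14 (2Z,6Z)-2,7-bis[(3Z)-8-methylnona-3,7-dien-1-yl]octa-2,6-diene-1,8-diol
Conditions: i-Bu2AlH (5 equiv), CH2Cl2, −78 → 0 °C; aqueous potassium sodium tartrate
Reagents that add atoms: none
Why: i-Bu2AlH reduces the conjugated esters by 1,2-addition only and so gives the bis-allylic diol with all six alkene geometries intact.

Step 8
Reactants: 14 (2Z,6Z)-2,7-bis[(3Z)-8-methylnona-3,7-dien-1-yl]octa-2,6-diene-1,8-diol
Product: 15 dimethyl (2R,2'R)-2,2'-{butane-1,4-diylidenebis[(2R,5Z)-oxane-5,2-diyl]}bis(6-methylhept-5-enoate)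
Conditions: PdCl2(MeCN)2 (10 mol %), 2,2'-(propane-2,2-diyl)bis(4-phenyl-4,5-dihydro-1,3-oxazole) (12 mol %, the enantiomer that delivers the (2R) oxane), p-benzoquinone (3 equiv), CO (1 atm), MeOH–CH2Cl2 (1:1), 0 °C → rt
Reagents that add atoms: carbon monoxide, [C-]#[O+]; methanol, CO
Why: Proposed new method: the chiral bis(oxazoline) complex of divalent palladium binds one enantioface of each (Z)-1,2-disubstituted alkene, the allylic hydroxyl attacks the nearer alkene carbon (the future oxane C-2) from the face opposite to the metal (anti alkoxypalladation), CO inserts into the secondary C–Pd bond with retention, and methanolysis of the acylpalladium gives the methyl ester and zerovalent palladium, which p-benzoquinone reoxidises. The closest known reaction type is the intramolecular alkoxypalladation–methoxycarbonylation of hydroxy alkenes (Semmelhack reaction), for which anti addition across internal alkenes is established, joined with ligand-controlled enantioselective Wacker-type cyclisation–carbonylations; new here is enantiofacial control on a 1,2-dialkyl (Z)-alkene with an aliphatic alcohol, used twice in one molecule. Each oxane ring closes in the 6-exo-trig mode through a chair-like array in which the sp2 carbon of the tether limits rotation. The oxane C-2 centre (R) is set by the ligand-controlled choice of alkene face, and the ester α-carbon (R) follows from it stereospecifically, because anti addition of O and CO2Me to a (Z)-alkene can give only this relative configuration. The step needs chemoselectivity among six alkenes and 6-exo over 7-endo regioselectivity: the four trisubstituted alkenes bind palladium poorly and have no hydroxyl in ring-forming reach, only attack at the nearer carbon of the (Z)-alkene gives a six-membered ring, and the CO atmosphere lets insertion outrun β-hydride elimination. As the two ends react independently, an error at one end is diverted mainly into the meso diastereomer, which raises the enantiomeric purity of the C2-symmetric product (Horeau principle).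

Step 9
Reactants: 15 dimethyl (2R,2'R)-2,2'-{butane-1,4-diylidenebis[(2R,5Z)-oxane-5,2-diyl]}bis(6-methylhept-5-enoate)
Product: 17 (2R,2'R)-2,2'-{butane-1,4-diylidenebis[(2R,5Z)-oxane-5,2-diyl]}bis(6-methylhept-5-enal), via bis(diisobutylaluminium hemiacetal) 16 (not isolated)
Conditions: i-Bu2AlH (2.2 equiv), CH2Cl2, −78 °C; MeOH, then aqueous potassium sodium tartrate, −78 °C → rt
Reagents that add atoms: none
Why: Partial ester reduction: at −78 °C the tetrahedral aluminium hemiacetal is held by chelation to the β-oxygen of the oxane and collapses to the aldehyde only on work-up, so reduction should stop at the aldehyde without epimerising the α-stereocentre.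

Step 10
Reactants: 17 (2R,2'R)-2,2'-{butane-1,4-diylidenebis[(2R,5Z)-oxane-5,2-diyl]}bis(6-methylhept-5-enal)
Product: 18 testudinariol A
Conditions: Me2AlCl (2.2 equiv, 1.1 per aldehyde), CH2Cl2, −78 → −40 °C
Reagents that add atoms: none
Why: Intramolecular carbonyl-ene reaction: the nearer carbon of each trisubstituted alkene adds to the aluminium-bound aldehyde in a five-ring-forming cyclic transition state that passes a methyl hydrogen to oxygen, which forces OH and the new isopropenyl group cis, while the bulky oxanyl group on the α-carbon stays anti to the complexed oxygen in the non-chelated arrangement, so OH ends trans to it; loss of methane from the aluminium alkoxide removes the proton that could start Prins side reactions.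

**Compound list**

1 | but-3-yn-1-ol | C#CCCO | starting material
2 | 5-bromo-2-methylpent-2-ene | CC(C)=CCCBr | starting material
3 | dilithium salt of but-3-yn-1-ol (lithiated at C-4 and at O) | [Li]C#CCCO[Li] | intermediate
4 | 8-methylnon-7-en-3-yn-1-ol | CC(C)=CCCC#CCCO | intermediate
5 | (3Z)-8-methylnona-3,7-dien-1-ol | CC(C)=CCC/C=C\CCO | intermediate
6 | (3Z)-1-iodo-8-methylnona-3,7-diene | CC(C)=CCC/C=C\CCI | intermediate
7 | ethyl 2-[bis(2-methylphenoxy)phosphoryl]acetate | CCOC(=O)CP(=O)(Oc1ccccc1C)Oc1ccccc1C | starting material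
8 | sodium enolate of 7 | CCOC([O-])=CP(=O)(Oc1ccccc1C)Oc1ccccc1C.[Na+] | intermediate
9 | ethyl (5Z)-2-[bis(2-methylphenoxy)phosphoryl]-10-methylundeca-5,9-dienoate (racemic at C-2) | CCOC(=O)C(CC/C=C\CCC=C(C)C)P(=O)(Oc1ccccc1C)Oc1ccccc1C | intermediate
10 | 2,5-dimethoxytetrahydrofuran (cis/trans mixture) | COC1CCC(OC)O1 | starting material
11 | butanedial (succinaldehyde) | O=CCCC=O | intermediate
12 | sodium salt of 9 (phosphonate-stabilised ester enolate) | CCOC([O-])=C(CC/C=C\CCC=C(C)C)P(=O)(Oc1ccccc1C)Oc1ccccc1C.[Na+] | intermediate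
13 | diethyl (2Z,6Z)-2,7-bis[(3Z)-8-methylnona-3,7-dien-1-yl]octa-2,6-dienedioate (each ester cis to the central CH2CH2 chain) | CC(C)=CCC/C=C\CC/C(C(=O)OCC)=C/CC/C=C(C(=O)OCC)/CC/C=C\CCC=C(C)C | intermediate
14 | (2Z,6Z)-2,7-bis[(3Z)-8-methylnona-3,7-dien-1-yl]octa-2,6-diene-1,8-diol | CC(C)=CCC/C=C\CC/C(CO)=C/CC/C=C(CO)/CC/C=C\CCC=C(C)C | intermediate
15 | dimethyl (2R,2'R)-2,2'-{butane-1,4-diylidenebis[(2R,5Z)-oxane-5,2-diyl]}bis(6-methylhept-5-enoate) | CC(C)=CCC[C@H]([C@H]1CC/C(=C/CC/C=C2/CC[C@H]([C@H](C(=O)OC)CCC=C(C)C)OC2)CO1)C(=O)OC | intermediate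
16 | bis(diisobutylaluminium hemiacetal) of 15 (hemiacetal carbons unassigned) | CC(C)=CCC[C@H]([C@H]1CC/C(=C/CC/C=C2/CC[C@H]([C@H](C(OC)O[Al](CC(C)C)CC(C)C)CCC=C(C)C)OC2)CO1)C(OC)O[Al](CC(C)C)CC(C)C | intermediate
17 | (2R,2'R)-2,2'-{butane-1,4-diylidenebis[(2R,5Z)-oxane-5,2-diyl]}bis(6-methylhept-5-enal) | CC(C)=CCC[C@H]([C@H]1CC/C(=C/CC/C=C2/CC[C@H]([C@H](C=O)CCC=C(C)C)OC2)CO1)C=O | intermediate
18 | testudinariol A, (1S,2S,5R,1'S,2'S,5'R)-2,2'-{butane-1,4-diylidenebis[(2R,5Z)-oxane-5,2-diyl]}bis[5-(prop-1-en-2-yl)cyclopentan-1-ol] | C=C(C)[C@H]1CC[C@H]([C@H]2CC/C(=C/CC/C=C3/CC[C@H]([C@H]4CC[C@H](C(=C)C)[C@@H]4O)OC3)CO2)[C@H]1O | target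

**Step count**

Total step count: 10. Longest linear sequence: 9 (steps 1–4 and 6–10; step 5 is a one-step side branch).

**Steps most likely to fail**

Step 8 (Proposed new method). What may go wrong:
- too little enantiofacial discrimination of the (Z)-alkene, or racemic turnover by ligand-free palladium;
- partial switch to syn alkoxypalladation, which would invert the relative configuration of C-2 and the α-carbon;
- (Z)/(E) isomerisation or β-hydride elimination before CO insertion.

Fallback by known chemistry, setting out from 7 and 11 and coming back at 15. Phosphonate 7 is alkylated with 4-bromobut-1-ene (NaH, THF–DMSO) to ethyl 2-[bis(2-methylphenoxy)phosphoryl]hex-5-enoate F1. Twofold Ando olefination of 11 with its sodium salt gives diethyl (2Z,6Z)-2,7-di(but-3-en-1-yl)octa-2,6-dienedioate F2. i-Bu2AlH gives (2Z,6Z)-2,7-di(but-3-en-1-yl)octa-2,6-diene-1,8-diol F3. Twofold cross-metathesis of the terminal alkenes with methyl acrylate (second-generation Hoveyda–Grubbs catalyst RuCl2(H2IMes)(=CH–C6H4–2-O-i-Pr), CH2Cl2, 40 °C) gives dimethyl (2E,6Z,10Z,14E)-6,11-bis(hydroxymethyl)hexadeca-2,6,10,14-tetraenedioate F4. A catalytic enantioselective intramolecular oxa-Michael addition (bifunctional iminophosphorane–thiourea organocatalyst, toluene, rt; a reaction type established for hydroxy enoates giving 2-substituted oxanes) closes both rings 6-exo-trig to dimethyl 2,2'-{butane-1,4-diylidenebis[(2R,5Z)-oxane-5,2-diyl]}diacetate F5. The bis(lithium enolate) of F5 (LiN(i-Pr)2, THF–DMPU, −78 °C) is alkylated with bromide 2 in the Frater–Seebach sense for β-oxygenated ester enolates, anti to the ring C–O bond, which is the relative configuration of 15.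

Step 10. What may go wrong:
- chelation of aluminium between aldehyde and oxane oxygen, which would reverse the 1,2-induction;
- a stepwise Prins-type course that loosens the cis OH/isopropenyl control or ends in chloride capture;
- Lewis-acid-induced β-elimination that opens the oxane or epimerises the α-carbon.

Fallback by known chemistry, setting out from 7 and 11, running through F1 to F5 as above, and coming back at 18. The bis(lithium enolate) of F5 is alkylated with 5-iodopenta-1,2-diene to dimethyl (2R,2'R)-2,2'-{butane-1,4-diylidenebis[(2R,5Z)-oxane-5,2-diyl]}bis(hepta-5,6-dienoate) F6. i-Bu2AlH at −78 °C gives (2R,2'R)-2,2'-{butane-1,4-diylidenebis[(2R,5Z)-oxane-5,2-diyl]}bis(hepta-5,6-dienal) F7. Twofold nickel-catalysed alkylative cyclisation of the allenyl aldehydes (Ni(cod)2 as source of zerovalent nickel, Me2Zn, THF, 0 °C) then forms each C(OH)–C bond through an oxanickelacycle and transfers methyl to the central allene carbon. Under these neutral conditions OH should end cis to the new isopropenyl group and trans to the α-substituent, giving 18.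

Step 9. What may go wrong:
- early collapse of the aluminium hemiacetal with over-reduction to the alcohol;
- incomplete reduction at one end, leaving mixed oxidation levels.

Fallback, setting out from 15 and coming back at 17. LiAlH4 (THF, 0 °C) reduces both esters fully to (2S,2'S)-2,2'-{butane-1,4-diylidenebis[(2R,5Z)-oxane-5,2-diyl]}bis(6-methylhept-5-en-1-ol) F8. Dess–Martin periodinane (NaHCO3, CH2Cl2, 0 °C) oxidises F8 to 17.

**Further compounds**

F1 | step 8 | ethyl 2-[bis(2-methylphenoxy)phosphoryl]hex-5-enoate | CCOC(=O)C(CCC=C)P(=O)(Oc1ccccc1C)Oc1ccccc1C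
F2 | step 8 | diethyl (2Z,6Z)-2,7-di(but-3-en-1-yl)octa-2,6-dienedioate | C=CCC/C(C(=O)OCC)=C/CC/C=C(C(=O)OCC)/CCC=C
F3 | step 8 | (2Z,6Z)-2,7-di(but-3-en-1-yl)octa-2,6-diene-1,8-diol | C=CCC/C(CO)=C/CC/C=C(CO)/CCC=C
F4 | step 8 | dimethyl (2E,6Z,10Z,14E)-6,11-bis(hydroxymethyl)hexadeca-2,6,10,14-tetraenedioate | COC(=O)/C=C/CC/C(CO)=C/CC/C=C(CO)/CC/C=C/C(=O)OC
F5 | step 8 | dimethyl 2,2'-{butane-1,4-diylidenebis[(2R,5Z)-oxane-5,2-diyl]}diacetate | COC(=O)C[C@H]1CC/C(=C/CC/C=C2/CC[C@H](CC(=O)OC)OC2)CO1
F6 | step 10 | dimethyl (2R,2'R)-2,2'-{butane-1,4-diylidenebis[(2R,5Z)-oxane-5,2-diyl]}bis(hepta-5,6-dienoate) | C=C=CCC[C@H]([C@H]1CC/C(=C/CC/C=C2/CC[C@H]([C@H](C(=O)OC)CCC=C=C)OC2)CO1)C(=O)OC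
F7 | step 10 | (2R,2'R)-2,2'-{butane-1,4-diylidenebis[(2R,5Z)-oxane-5,2-diyl]}bis(hepta-5,6-dienal) | C=C=CCC[C@H]([C@H]1CC/C(=C/CC/C=C2/CC[C@H]([C@H](C=O)CCC=C=C)OC2)CO1)C=O
F8 | step 9 | (2S,2'S)-2,2'-{butane-1,4-diylidenebis[(2R,5Z)-oxane-5,2-diyl]}bis(6-methylhept-5-en-1-ol) | CC(C)=CCC[C@H]([C@H]1CC/C(=C/CC/C=C2/CC[C@H]([C@H](CO)CCC=C(C)C)OC2)CO1)CO
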